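**Strategy.** The cyclohexene ring (carotenoid numbering: C1 = CMe2, C2 = stereocentre, C5=C6 the ring alkene) hides a limonene: its gem-dimethyl carbon C1 next to C2 is an isopropenyl group plus one hydrogen, and C2, like C2' of the acyclic end, maps onto C4 of (R)-limonene. Cutting the limonene ring gives one keto-aldehyde for both ends. The key step closes the C1–C6 bond: iron-hydride hydrogen-atom transfer turns the isopropenyl group into a tertiary radical that attacks the central carbon of an allenylphosphonate. Unlike the biosynthetic cation, this radical cannot scramble C2. One operation builds the ring, the quaternary C1 and the tetrasubstituted C5=C6 bond and leaves a C7 phosphonate for the polyene; the precursor is an acyclic isopropenyl allenylphosphonate.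

Key step: step 5

Remark: carotenoid numbering is used throughout (primed numbers for the acyclic half of the molecule), and crocetindialdehyde (8,8'-diapocarotene-8,8'-dial) is taken as a purchased carotenoid building block.

**Step 1**
Reactants: 1 (4R)-limonene 1,2-oxide (cis/trans mixture, from (R)-limonene)
Product: 3 (3R)-6-oxo-3-(prop-1-en-2-yl)heptanal, via limonene-1,2-diol 2 (not isolated)
Conditions: H5IO6 (1.1 equiv), THF/H2O, 0 °C to rt
Reagents that add atoms: water, O
Why: Periodic acid opens the epoxide to the 1,2-diol and cleaves it in the same flask (epoxide hydrolysis followed by Malaprade glycol cleavage), so both epoxide diastereomers converge on one keto-aldehyde and the isopropenyl group and the stereocentre (limonene C4, the future C2 and C2') are not touched.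

**Step 2**
Reactants: 3 (3R)-6-oxo-3-(prop-1-en-2-yl)heptanal
Product: 4 ethyl (2E,5R)-2-methyl-8-oxo-5-(prop-1-en-2-yl)non-2-enoate
Conditions: Ph3P=C(CH3)CO2Et (1.1 equiv), CH2Cl2, 0 °C to rt
Reagents that add atoms: ethyl 2-(triphenyl-λ5-phosphanylidene)propanoate, CCOC(=O)C(C)=P(c1ccccc1)(c1ccccc1)c1ccccc1
Why: The stabilised ylide reacts only with the aldehyde (Wittig olefination) and gives the (E)-2-methyl enoate, which is the whole C2 side chain at the ester oxidation level and a group that can neither donate nor accept in the later radical step.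

**Step 3**
Reactants: 4 ethyl (2E,5R)-2-methyl-8-oxo-5-(prop-1-en-2-yl)non-2-enoate
Product: 5 ethyl (2E,5R)-8-hydroxy-2,8-dimethyl-5-(prop-1-en-2-yl)dec-2-en-9-ynoate (both C8 epimers)
Conditions: HC≡CMgBr (1.3 equiv), THF, −40 to 0 °C; aq NH4Cl
Reagents that add atoms: ethynylmagnesium bromide, C#C[Mg]Br
Why: Grignard 1,2-addition of the acetylide to the methyl ketone outpaces attack on the α-methyl enoate at low temperature; the new carbinol centre forms without control, which does not matter because it becomes sp2 in the next step.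

**Step 4**
Reactants: 5 ethyl (2E,5R)-8-hydroxy-2,8-dimethyl-5-(prop-1-en-2-yl)dec-2-en-9-ynoate
Product: 7 ethyl (2E,5R)-10-(diethoxyphosphoryl)-2,8-dimethyl-5-(prop-1-en-2-yl)deca-2,8,9-trienoate (both allene diastereomers), via propargyl diethyl phosphite 6 (not isolated)
Conditions: ClP(OEt)2 (1.2 equiv), Et3N, CH2Cl2, −78 °C to rt
Reagents that add atoms: diethyl chlorophosphite, CCOP(Cl)OCC
Why: O-Phosphitylation of the tertiary propargylic alcohol is followed on warming by the [2,3]-sigmatropic propargyl phosphite to allenylphosphonate rearrangement (Horner–Mark rearrangement); the allene axis forms without control and is erased in step 5.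

**Step 5**
Reactants: 7 ethyl (2E,5R)-10-(diethoxyphosphoryl)-2,8-dimethyl-5-(prop-1-en-2-yl)deca-2,8,9-trienoate
Product: 8 ethyl (2E)-4-{(1R)-3-[(diethoxyphosphoryl)methyl]-2,2,4-trimethylcyclohex-3-en-1-yl}-2-methylbut-2-enoate
Conditions: Fe(acac)3 (0.5 equiv), PhSiH3 (2.5 equiv), EtOH/(CH2OH)2 5:1, 0.01 M, 60 °C
Reagents that add atoms: none
Why: Proposed new method: the iron hydride formed from Fe(acac)3 and PhSiH3 in EtOH should transfer a hydrogen atom to the CH2 terminus of the isopropenyl group, the tertiary radical at the future C1 should add to the central allene carbon (future C6), and the phosphonate-stabilised allyl radical over C5–C6–C7 should then be reduced and protonated at C7. The closest known reaction type is the iron-hydride (MHAT) reductive olefin coupling, that is, the hydrogen-atom-transfer-initiated Giese cyclisation onto vinyl phosphonates, vinyl sulfones and enones, together with the known preference of carbon radicals for the central carbon of acceptor-substituted allenes; an allenylphosphonate has not been shown as the acceptor. The six-membered ring closes in a 6-exo mode with respect to the phosphonate-conjugated C6=C7 π bond (6-endo with respect to C5=C6), by attack on an sp carbon. No stereocentre is created, since C1 ends with two methyl groups, and C2 keeps the configuration of limonene C4 because a radical at C1, unlike the cation of the biosynthetic closure, does not trigger a 1,2-hydride shift from C2. The step needs hydrogen-atom transfer to the isopropenyl group and not to the allene or the enoate, attack at C6 and not at C5, and hydrogen delivery to C7 and not to C5. These are expected to be secured by the electron-poor and fully substituted allene, the polarity match between a nucleophilic tertiary radical and C6, the 4-exo strain of the path to the side-chain enoate, and the lower hindrance at C7 that also keeps the tetrasubstituted C5=C6 bond.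

**Step 6**
Reactants: 8 ethyl (2E)-4-{(1R)-3-[(diethoxyphosphoryl)methyl]-2,2,4-trimethylcyclohex-3-en-1-yl}-2-methylbut-2-enoate
Product: 9 diethyl ({(5R)-5-[(2E)-4-hydroxy-3-methylbut-2-en-1-yl]-2,6,6-trimethylcyclohex-1-en-1-yl}methyl)phosphonate
Conditions: iBu2AlH (2.5 equiv), CH2Cl2, −78 °C; aq potassium sodium tartrate work-up
Reagents that add atoms: none
Why: Low-temperature 1,2-reduction of the conjugated ester by the aluminium hydride gives the (E)-allylic alcohol and leaves the phosphonate diester and the tetrasubstituted ring alkene alone.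

**Step 7**
Reactants: 9 diethyl ({(5R)-5-[(2E)-4-hydroxy-3-methylbut-2-en-1-yl]-2,6,6-trimethylcyclohex-1-en-1-yl}methyl)phosphonate; 10 crocetindialdehyde, (all-E)-2,6,11,15-tetramethylhexadeca-2,4,6,8,10,12,14-heptaenedial
Product: 11 (2E,4E,6E,8E,10E,12E,14E,16E)-17-{(5R)-5-[(2E)-4-hydroxy-3-methylbut-2-en-1-yl]-2,6,6-trimethylcyclohex-1-en-1-yl}-2,6,11,15-tetramethylheptadeca-2,4,6,8,10,12,14,16-octaenal
Conditions: 9, KN(SiMe3)2 (2.1 equiv), THF, −78 °C; then added to 10 (3 equiv), THF, −40 °C to rt, dark, Ar
Reagents that add atoms: none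
Why: Horner–Wadsworth–Emmons olefination of the allylic phosphonate carbanion (formed beside the alkoxide by two equivalents of base) with an excess of the symmetrical dialdehyde should stop at the mono-adduct and give the (E)-C7=C8 bond, since the Z isomer would clash with the ring methyl groups.

**Step 8**
Reactants: 3 (3R)-6-oxo-3-(prop-1-en-2-yl)heptanal
Product: 12 (5R)-8-methyl-5-(prop-1-en-2-yl)non-7-en-2-one
Conditions: iPrPPh3+ I−, nBuLi, THF, 0 °C; then 3, −78 to 0 °C
Reagents that add atoms: isopropylidenetriphenylphosphorane (made in the flask from isopropyltriphenylphosphonium iodide and nBuLi), CC(C)=P(c1ccccc1)(c1ccccc1)c1ccccc1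
Why: Wittig olefination with the non-stabilised isopropylidene ylide converts the aldehyde into the 3-methylbut-2-enyl group, the hindered ylide being far slower toward the methyl ketone.

**Step 9**
Reactants: 12 (5R)-8-methyl-5-(prop-1-en-2-yl)non-7-en-2-one
Product: 14 (3R)-2-methyl-3-(3-methylbut-2-en-1-yl)heptane-2,6-diol (both C6 epimers), via alkylmercury acetate 13 (not isolated)
Conditions: Hg(OAc)2 (1.05 equiv), THF/H2O 1:1, rt; then 3 M NaOH, NaBH4 (excess), 0 °C to rt
Reagents that add atoms: water, O
Why: Markovnikov oxymercuration prefers the 1,1-disubstituted isopropenyl group strongly over the trisubstituted alkene (as in limonene to α-terpineol) and installs the tertiary hydroxyl of C1', while the NaBH4 of the demercuration also reduces the ketone to a carbinol mixture that step 10 reoxidises.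

**Step 10**
Reactants: 14 (3R)-2-methyl-3-(3-methylbut-2-en-1-yl)heptane-2,6-diol
Product: 16 (3E,5S)-6-hydroxy-6-methyl-5-(3-methylbut-2-en-1-yl)hept-3-en-2-one, via hydroxy ketone 15 (not isolated)
Conditions: IBX (3 equiv), DMSO, 70 °C
Reagents that add atoms: none
Why: IBX first oxidises the secondary alcohol and then dehydrogenates the methyl ketone (IBX-mediated α,β-dehydrogenation), which is possible only on the side that carries a β-hydrogen and gives the (E)-enone; the tertiary alcohol and the trisubstituted alkene are expected to survive.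

**Step 11**
Reactants: 16 (3E,5S)-6-hydroxy-6-methyl-5-(3-methylbut-2-en-1-yl)hept-3-en-2-one
Product: 17 (4E,6S)-3,7-dimethyl-6-(3-methylbut-2-en-1-yl)octa-1,4-diene-3,7-diol (both C3 epimers)
Conditions: CH2=CHMgBr (3 equiv), THF, −78 to 0 °C; aq NH4Cl
Reagents that add atoms: vinylmagnesium bromide, C=C[Mg]Br
Why: Grignard 1,2-addition to the methyl enone, the reaction that turns ionones into their vinyl carbinols, gives the bis-allylic tertiary alcohol whose new carbinol centre is removed in step 12.

**Step 12**
Reactants: 17 (4E,6S)-3,7-dimethyl-6-(3-methylbut-2-en-1-yl)octa-1,4-diene-3,7-diol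
Product: 18 [(2E,4E,6S)-7-hydroxy-3,7-dimethyl-6-(3-methylbut-2-en-1-yl)octa-2,4-dien-1-yl]triphenylphosphonium bromide
Conditions: PPh3·HBr (1.05 equiv), MeOH, rt; recrystallisation to the (2E,4E) salt
Reagents that add atoms: triphenylphosphine hydrobromide, [Br-].[PH+](c1ccccc1)(c1ccccc1)c1ccccc1
Why: Acid ionises the bis-allylic tertiary alcohol to a pentadienyl cation that PPh3 captures at the unhindered primary terminus (allylic transposition, the standard entry to polyenyl Wittig salts), which gives the conjugated dienyl salt without involving C2'.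

**Step 13**
Reactants: 11 (2E,4E,6E,8E,10E,12E,14E,16E)-17-{(5R)-5-[(2E)-4-hydroxy-3-methylbut-2-en-1-yl]-2,6,6-trimethylcyclohex-1-en-1-yl}-2,6,11,15-tetramethylheptadeca-2,4,6,8,10,12,14,16-octaenal; 18 [(2E,4E,6S)-7-hydroxy-3,7-dimethyl-6-(3-methylbut-2-en-1-yl)octa-2,4-dien-1-yl]triphenylphosphonium bromide
Product: 19 (all-E,2R,2'S)-2-[(2E)-4-hydroxy-3-methylbut-2-en-1-yl]-2'-(3-methylbut-2-en-1-yl)-3',4'-didehydro-1',2'-dihydro-β,ψ-caroten-1'-ol (the target)
Conditions: NaOMe (1.3 equiv), MeOH/CH2Cl2, 0 °C to rt, dark, Ar; then EtOH, reflux (Z to E), crystallisation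
Reagents that add atoms: none
Why: Wittig olefination of the polyenal with the allylic ylide, a reaction that tolerates free hydroxyl groups in methanol, forms the C7'=C8' bond, and the hindered Z isomer of this bond goes over to E on heating as is usual for carotenoids.

**Compound list**
1 | (4R)-limonene 1,2-oxide, (4R)-1-methyl-4-(prop-1-en-2-yl)-7-oxabicyclo[4.1.0]heptane, cis/trans mixture | CC12OC1C[C@@H](CC2)C(C)=C | starting material
2 | (4R)-1-methyl-4-(prop-1-en-2-yl)cyclohexane-1,2-diol (limonene-1,2-diol) | CC1(O)CC[C@H](CC1O)C(C)=C | intermediate (not isolated)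
3 | (3R)-6-oxo-3-(prop-1-en-2-yl)heptanal | O=CC[C@@H](CCC(C)=O)C(C)=C | intermediate
4 | ethyl (2E,5R)-2-methyl-8-oxo-5-(prop-1-en-2-yl)non-2-enoate | CCOC(=O)/C(C)=C/C[C@@H](CCC(C)=O)C(C)=C | intermediate
5 | ethyl (2E,5R)-8-hydroxy-2,8-dimethyl-5-(prop-1-en-2-yl)dec-2-en-9-ynoate, both C8 epimers | CCOC(=O)/C(C)=C/C[C@@H](CCC(C)(O)C#C)C(C)=C | intermediate
6 | ethyl (2E,5R)-8-[(diethoxyphosphanyl)oxy]-2,8-dimethyl-5-(prop-1-en-2-yl)dec-2-en-9-ynoate | CCOC(=O)/C(C)=C/C[C@@H](CCC(C)(OP(OCC)OCC)C#C)C(C)=C | intermediate (not isolated)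
7 | ethyl (2E,5R)-10-(diethoxyphosphoryl)-2,8-dimethyl-5-(prop-1-en-2-yl)deca-2,8,9-trienoate, both allene diastereomers | CCOC(=O)/C(C)=C/C[C@@H](CCC(C)=C=CP(=O)(OCC)OCC)C(C)=C | intermediate
8 | ethyl (2E)-4-{(1R)-3-[(diethoxyphosphoryl)methyl]-2,2,4-trimethylcyclohex-3-en-1-yl}-2-methylbut-2-enoate | CCOC(=O)/C(C)=C/C[C@H]1CCC(C)=C(CP(=O)(OCC)OCC)C1(C)C | intermediate
9 | diethyl ({(5R)-5-[(2E)-4-hydroxy-3-methylbut-2-en-1-yl]-2,6,6-trimethylcyclohex-1-en-1-yl}methyl)phosphonate | OC/C(C)=C/C[C@H]1CCC(C)=C(CP(=O)(OCC)OCC)C1(C)C | intermediate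
10 | crocetindialdehyde, (2E,4E,6E,8E,10E,12E,14E)-2,6,11,15-tetramethylhexadeca-2,4,6,8,10,12,14-heptaenedial | O=C/C(C)=C/C=C/C(C)=C/C=C/C=C(C)/C=C/C=C(C)/C=O | starting material
11 | (2E,4E,6E,8E,10E,12E,14E,16E)-17-{(5R)-5-[(2E)-4-hydroxy-3-methylbut-2-en-1-yl]-2,6,6-trimethylcyclohex-1-en-1-yl}-2,6,11,15-tetramethylheptadeca-2,4,6,8,10,12,14,16-octaenal | O=C/C(C)=C/C=C/C(C)=C/C=C/C=C(C)/C=C/C=C(C)/C=C/C1=C(C)CC[C@H](C/C=C(\C)CO)C1(C)C | intermediate
12 | (5R)-8-methyl-5-(prop-1-en-2-yl)non-7-en-2-one | CC(C)=CC[C@@H](CCC(C)=O)C(C)=C | intermediate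
13 | {(3R)-2-hydroxy-2-methyl-3-(3-methylbut-2-en-1-yl)-6-oxoheptyl}mercury acetate, both C2 epimers | CC(C)=CC[C@@H](CCC(C)=O)C(C)(O)C[Hg]OC(C)=O | intermediate (not isolated)
14 | (3R)-2-methyl-3-(3-methylbut-2-en-1-yl)heptane-2,6-diol, both C6 epimers | CC(C)=CC[C@@H](CCC(C)O)C(C)(C)O | intermediate
15 | (5R)-6-hydroxy-6-methyl-5-(3-methylbut-2-en-1-yl)heptan-2-one | CC(C)=CC[C@@H](CCC(C)=O)C(C)(C)O | intermediate (not isolated)
16 | (3E,5S)-6-hydroxy-6-methyl-5-(3-methylbut-2-en-1-yl)hept-3-en-2-one | CC(C)=CC[C@@H](/C=C/C(C)=O)C(C)(C)O | intermediate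
17 | (4E,6S)-3,7-dimethyl-6-(3-methylbut-2-en-1-yl)octa-1,4-diene-3,7-diol, both C3 epimers | CC(C)=CC[C@@H](/C=C/C(C)(O)C=C)C(C)(C)O | intermediate
18 | [(2E,4E,6S)-7-hydroxy-3,7-dimethyl-6-(3-methylbut-2-en-1-yl)octa-2,4-dien-1-yl]triphenylphosphonium bromide | CC(C)=CC[C@@H](/C=C/C(C)=C/C[P+](c1ccccc1)(c1ccccc1)c1ccccc1)C(C)(C)O.[Br-] | intermediate
19 | (all-E,2R,2'S)-2-[(2E)-4-hydroxy-3-methylbut-2-en-1-yl]-2'-(3-methylbut-2-en-1-yl)-3',4'-didehydro-1',2'-dihydro-β,ψ-caroten-1'-ol | CC(C)=CC[C@@H](/C=C/C(C)=C/C=C/C(C)=C/C=C/C(C)=C/C=C/C=C(C)/C=C/C=C(C)/C=C/C1=C(C)CC[C@H](C/C=C(\C)CO)C1(C)C)C(C)(C)O | target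

**Step count.** Total: 13 steps. Longest linear sequence: 8 steps (steps 1, 2, 3, 4, 5, 6, 7 and 13).

**Steps most likely to fail**

1. Step 5 (Proposed new method). The hydrogen atom may go to the allene instead of the isopropenyl group, the tertiary radical may be reduced before it closes, or hydrogen may be delivered to C5 of the allyl radical so that the double bond ends up exocyclic. Reversible hydrogen-atom transfer could also move the alkene to C1=C2 and erode C2. The fallback uses known chemistry, sets out from 4 and comes back at 8. Addition of CH2=CHMgBr to the ketone of 4 gives the vinyl carbinol F1. PBr3 converts it with allylic transposition into the primary allylic bromide F2. A Michaelis–Arbuzov reaction with P(OEt)3 gives the allylic phosphonate F3. Proton-initiated cation–olefin cyclisation (ClSO3H, 2-nitropropane, −78 °C), the closure by which geranyl sulfones and phosphonates are turned into cyclogeranyl ones, then forms the same C1–C6 bond and gives 8 after acid equilibration to the C5=C6 isomer. Because this closure passes through a cation next to C2, the enantiomeric purity at C2 would have to be checked at 8.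

2. Step 10. The enone may be oxidised further to a dienone, and C5 may epimerise through the dienol under hot IBX. The fallback sets out from 14 and comes back at 16. Dess–Martin periodinane oxidises the secondary alcohol, and hydroxy ketone 15 is isolated. Me3SiCl/NaI/Et3N in MeCN forms the more substituted silyl enol ether and silylates the tertiary alcohol, which gives the bis-silyl compound F4. Pd(OAc)2 in MeCN (Saegusa–Ito dehydrogenation) gives the silylated enone F5, and citric acid in aqueous MeOH frees 16.

3. Step 7. The symmetrical dialdehyde may be olefinated twice, and the β-oxido phosphonate of the hindered, doubly charged carbanion may collapse slowly. The fallback reverses the order of union; it sets out from 18 (with 10 and 9) and comes back at 19. Wittig reaction of 18 with an excess of 10 (NaOMe, MeOH/CH2Cl2) gives the decaenal F6. Olefination of F6 with the dianion of 9 (KN(SiMe3)2, THF) then gives 19 directly, so that the phosphonate carbanion meets a single aldehyde group and can be used in excess.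

**Further compounds**
F1 | step 5 | ethyl (2E,5R)-8-hydroxy-2,8-dimethyl-5-(prop-1-en-2-yl)deca-2,9-dienoate, both C8 epimers | CCOC(=O)/C(C)=C/C[C@@H](CCC(C)(O)C=C)C(C)=C
F2 | step 5 | ethyl (2E,5R)-10-bromo-2,8-dimethyl-5-(prop-1-en-2-yl)deca-2,8-dienoate, 8E/8Z mixture | CCOC(=O)/C(C)=C/C[C@@H](CCC(C)=CCBr)C(C)=C
F3 | step 5 | ethyl (2E,5R)-10-(diethoxyphosphoryl)-2,8-dimethyl-5-(prop-1-en-2-yl)deca-2,8-dienoate, 8E/8Z mixture | CCOC(=O)/C(C)=C/C[C@@H](CCC(C)=CCP(=O)(OCC)OCC)C(C)=C
F4 | step 10 | trimethyl{[(5S)-6-methyl-5-(3-methylbut-2-en-1-yl)-6-[(trimethylsilyl)oxy]hept-2-en-2-yl]oxy}silane | CC(C)=CC[C@@H](CC=C(C)O[Si](C)(C)C)C(C)(C)O[Si](C)(C)C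
F5 | step 10 | (3E,5S)-6-methyl-5-(3-methylbut-2-en-1-yl)-6-[(trimethylsilyl)oxy]hept-3-en-2-one | CC(C)=CC[C@@H](/C=C/C(C)=O)C(C)(C)O[Si](C)(C)C
F6 | step 7 | (2E,4E,6E,8E,10E,12E,14E,16E,18E,20E,22S)-23-hydroxy-2,6,11,15,19,23-hexamethyl-22-(3-methylbut-2-en-1-yl)tetracosa-2,4,6,8,10,12,14,16,18,20-decaenal | CC(C)=CC[C@@H](/C=C/C(C)=C/C=C/C(C)=C/C=C/C(C)=C/C=C/C=C(C)/C=C/C=C(C)/C=O)C(C)(C)O
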